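You cannot read the loss of target late in grey from two neighbouring readings: side product moves 5 percentage points between them, with a scatter of 1.5 points on each.

| flask | substrate | coupling partner | remark | time |
|---|---|---|---|---|
| grey | 0.50 M | 0.55 M | run made earlier |  |
| teal | 1 M | 0.55 M | run made earlier |  |
| birch | 0.50 M | 0.550 M | everything together in a closed stirred flask, run for 12 min | 12 min |
| larch | 0.50 M (fed, over 12.0 min) | 0.550 M | all but substrate at the start; substrate goes in evenly over 12.0 min, the run ends at 12 min | 12 min |
| ash | 0.50 M | 0.550 M | one stirred flow tank at steady state, fed with the mixture as stated, mean residence time 36.0 min |  |
| oak | 0.50 M | 0.550 M | a single well-mixed tank run continuously and read at steady state, 12 min in it on average |  |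

- grey (time / min: target / %, side product / %): 2.00: 31, 4; 4.00: 45, 9; 6.00: 55, 15; 8.00: 57, 18; 10.0: 62, 20; 12.0: 65, 25
- teal (time / min: target / %, side product / %): 0.200: 4, 1; 0.333: 7, 0; 0.500: 12, 0; 0.833: 15, 2; 1.33: 17, 2; 2.50: 28, 10

(each reading ± 1.5 percentage points)

- the set-up with the highest share of target in all that became target or side product, at the outlet or at the end ("none" if the first two lie within 2 percentage points) (birch / larch / ash / oak / none)
- share of target in all that became target or side product, at the outlet or at the end, birch
- share of target in all that became target or side product, at the outlet or at the end, larch
- share of target in all that became target or side product, at the outlet or at the end, ash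
- share of target in all that became target or side product, at the outlet or at the end, oak

- in percentages every species weighs as the substrate in it: one side product counts as two
- the stated concentrations are those of everything mixed, before any reaction; amounts are the same in each set-up
- the feed brings no volume worth counting
- the earlier runs were made in a closed, stirred flask

1. In grey, side product trails target, 4% against 31% at 2.00 min, so I read it as target lost later. It counts two, so the target ever made by 12.0 min is the standing target plus the side percentage over 2: 77.5% of the charge.

2. Call target lost per target made the loss ratio x. Then the share asked for is (1 − x)/(1 + x). Grey's mean x is 0.161, giving 72.3%. Birch repeats grey's charge and time, so that is my birch.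

3. Replace the curve by its mean. If x rises in step with c_target from nil, the end value is 0.323, twice the mean. Dividing by the final c_target, as a fraction of the charge, gives 0.496: the loss coefficient, x per unit of standing target.

4. A tank (back-mixing) works at its outlet state, so it pays the local x, not the mean. Oak's balance asks for progress divided by 12 min. Around 4.00 min, grey makes 0.0737 min⁻¹, above the 0.0412 min⁻¹ needed there. Around 6.00 min, it makes 0.0413 min⁻¹, below the 0.0521 min⁻¹ needed. I take the midpoint, 56.0%. With standing target equal to progress times (1 − x), oak's x is 0.217, and its share 64.3%.

5. Fed substrate in larch has spent 6.00 min in the flask on average, so I take grey at 6.00 min: 78.6%, above birch. My choice is larch.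

6. The weak link is the straight rise. From 6.00 min to 12.0 min, target lost per target made reads 0.333, while the coefficient at the mean c_target gives 0.298. That reading rests on a side-product difference of 10 points, so I keep the coefficient.

The forecast says 73% for birch, 82% for larch, 57% for ash and 66% for oak, best larch, holding that “what matters is how far the coupling partner is converted and how much back-mixing occurs”.

The flasks give 72.6% for birch, 80.8% for larch, 58.3% for ash and 65.3% for oak, best larch.

    substrate + coupling partner → target, rate k1*[substrate]*[coupling partner]^0.5 (k = 0.295 M⁻⁰·⁵ min⁻¹)
    substrate + target → side product (k = 0.142 M⁻¹ min⁻¹)

At the concentrations as charged, target in birch has a half-life of 9.8 min by loss to side product, shorter than the 12 min run. Ash holds its mixture 36.0 min on average, and target stands there at 50.1% of the substrate charged. Oak's share means x = 0.210, against my 0.217. For ash, the loss coefficient turns that standing target into x = 0.249, a share of 60.1%, where the flask gives 58.3%.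

The runs were generated by integration with constants of no real substance, noise included.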